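**Retrosynthetic overview**
- The last C=C of the curcuminoid chain is cut by a boron-templated aldol into the terpenyl-O-vanillin aldehyde and feruloylacetone. Both arene rings are bought as vanillin.
- The allylic aryl ether is cut by a Pd-catalysed cis-1,4 addition of vanillin to a vinyl epoxide, which also releases the ring hydroxyl.
- The vinyl epoxide comes in one flask from an acyclic keto aldehyde and a C5 dienylphosphonium salt: enamine 1,6-addition, intramolecular Wittig (cyclohexadiene ring, α-turmerone), then peracid (oxirane ring).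
- The keto aldehyde comes from (S)-citronellal by Schenck ene reaction and oxidative transposition. The side-chain stereocentre is from the chiral pool, the ring C–C stereocentre from the aminocatalyst, the C–O stereocentres from the epoxidation face.
- Ring order: carbocycle, then oxirane in the same operation; the oxirane is opened in the etherification and no further ring is made.

Assumption: chloro acetate 5 is bought (industrial C5 building block; an E/Z mixture is acceptable because both isomers converge on 8), and the enol tautomer of 16 is written as in the target SMILES.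

**Step 1**
Reactants: 1 (S)-citronellal, (3S)-3,7-dimethyloct-6-enal
Product: 3 (3S,5E)-7-hydroxy-3,7-dimethyloct-5-enal, via allylic hydroperoxide 2 (not isolated)
Conditions: O2, 5,10,15,20-tetraphenylporphyrin (0.5 mol %), white LED, CH2Cl2, 0 °C; then Me2S (2 equiv), 0 °C → rt; chromatography
Reagents that add atoms: singlet dioxygen, O=O
Why: Schenck ene reaction of the trisubstituted alkene followed by sulfide reduction gives the tertiary (5E) allylic alcohol together with the secondary regioisomer (about 1:1, removed by chromatography); the C3 stereocentre is untouched.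

**Step 2**
Reactants: 3 (3S,5E)-7-hydroxy-3,7-dimethyloct-5-enal
Product: 4 (3R)-3,7-dimethyl-5-oxooct-6-enal
Conditions: [C5H5NH][CrO3Cl] (2.5 equiv), Celite, CH2Cl2, rt
Reagents that add atoms: pyridinium chlorochromate, [O-][Cr](=O)(=O)Cl.c1cc[nH+]cc1
Why: Babler–Dauben oxidative 1,3-transposition ([3,3] shift of the tertiary allylic chromate ester, then oxidation) gives the β,β-dimethyl enone while the aldehyde is inert; C3 keeps its geometry and the descriptor changes from S to R only through the CIP priorities.

**Step 3**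
Reactants: 5 (2E)-4-chloro-3-methylbut-2-en-1-yl acetate; 6 triphenylphosphine
Product: 8 [(1E)-2-methylbuta-1,3-dien-1-yl]triphenylphosphonium chloride, via acetoxy phosphonium salt 7 (not isolated)
Conditions: PPh3 (1.0 equiv), MeCN, 70 °C; then Et3N (1.1 equiv), rt → 40 °C; precipitation with Et2O
Reagents that add atoms: none
Why: SN2 quaternisation of the allylic chloride, then ylide formation and vinylogous E1cB (1,4-) loss of acetate, the same way the parent butadienylphosphonium salt is made from a 4-halobut-2-enyl precursor.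

**Step 4**
Reactants: 4 (3R)-3,7-dimethyl-5-oxooct-6-enal; 8 [(1E)-2-methylbuta-1,3-dien-1-yl]triphenylphosphonium chloride
Product: 11 (6S)-2-methyl-6-[(1R,4R,6S)-1-methyl-7-oxabicyclo[4.1.0]hept-2-en-4-yl]hept-2-en-4-one, via phosphonium aldehyde 9 (not isolated), via α-turmerone 10 (not isolated)
Conditions: (R)-α,α-diphenylprolinol trimethylsilyl ether (20 mol %), PhCO2H (20 mol %), 8 (1.3 equiv), CH2Cl2, H2O (5 equiv), 0 °C → rt; then K2CO3 (2 equiv), 18-crown-6 (10 mol %), rt → 35 °C; then mCPBA (1.3 equiv), 0 °C, same flask; chromatography on Et3N-deactivated silica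
Reagents that add atoms: mCPBA (3-chloroperoxybenzoic acid), OOC(=O)c1cccc(Cl)c1
Why: Proposed new method: the aldehyde-selective enamine of 4 should add 1,6 to the cationic diene of 8 on the face left open by the (R)-catalyst (this fixes the ring CH that carries the side chain as R, catalyst control over the neighbouring methyl stereocentre), acid and water return aldehyde 9, carbonate then forms the allylic ylide that closes the cyclohexadiene ring by intramolecular Wittig reaction (10), and the buffered peracid epoxidises the more electron-rich trisubstituted diene bond mainly anti to the side chain to close the oxirane ring; the closest known reactions are the conjugate-addition/intramolecular-Wittig cyclohexadiene annulation of enolates with butadienyltriphenylphosphonium salts, Hayashi–Jørgensen enamine Michael additions, and regioselective peracid mono-epoxidation of 5-substituted cyclohexa-1,3-dienes.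

**Step 5**
Reactants: 11 (6S)-2-methyl-6-[(1R,4R,6S)-1-methyl-7-oxabicyclo[4.1.0]hept-2-en-4-yl]hept-2-en-4-one; 12 vanillin
Product: 13 4-{[(1R,4S,6R)-4-hydroxy-3-methyl-6-[(2S)-6-methyl-4-oxohept-5-en-2-yl]cyclohex-2-en-1-yl]oxy}-3-methoxybenzaldehyde
Conditions: Pd2(dba)3·CHCl3 (2.5 mol %), PPh3 (10 mol %), vanillin (1.2 equiv), THF, 0 °C → rt
Reagents that add atoms: none
Why: Tsuji–Trost opening of the vinyl epoxide: zerovalent palladium ionises the tertiary allylic C–O bond with inversion, the alkoxide deprotonates vanillin, and the phenoxide attacks the distal secondary allyl terminus anti to palladium, so the aryl ether ends cis to the hydroxyl (1,4-addition, net retention) and trans to the side chain.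

**Step 6**
Reactants: 12 vanillin; 14 acetylacetone
Product: 15 feruloylacetone, (1E,4Z)-5-hydroxy-1-(4-hydroxy-3-methoxyphenyl)hexa-1,4-dien-3-one (enol form)
Conditions: 14 (3 equiv), B2O3 (0.5 equiv), B(OnBu)3 (1 equiv), nBuNH2 (0.2 equiv), EtOAc, 80 °C; then 1 M HCl, 60 °C
Reagents that add atoms: none
Why: Pabon-type aldol condensation in which boron chelation blocks the central carbon so that only a terminal methyl condenses, with excess diketone holding the reaction at the mono-adduct; the new alkene is E.

**Step 7**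
Reactants: 13 4-{[(1R,4S,6R)-4-hydroxy-3-methyl-6-[(2S)-6-methyl-4-oxohept-5-en-2-yl]cyclohex-2-en-1-yl]oxy}-3-methoxybenzaldehyde; 15 feruloylacetone
Product: 16 bisabolocurcumin ether
Conditions: 15 (1.1 equiv), B2O3 (0.7 equiv), B(OnBu)3 (2 equiv), nBuNH2 (0.3 equiv), EtOAc, 70 °C; then 10% aq. AcOH, 40 °C
Reagents that add atoms: none
Why: a second boron-templated (Pabon) aldol condensation at the remaining methyl of 15 gives the E-styryl unit of the unsymmetrical curcuminoid; no stereocentre is touched and the mild acetic acid hydrolysis spares the allylic aryl ether.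

**Compound list**
1 | (S)-citronellal, (3S)-3,7-dimethyloct-6-enal | O=CC[C@@H](C)CCC=C(C)C | starting material
2 | (3S,5E)-7-hydroperoxy-3,7-dimethyloct-5-enal | O=CC[C@@H](C)C/C=C/C(C)(C)OO | intermediate (not isolated)
3 | (3S,5E)-7-hydroxy-3,7-dimethyloct-5-enal | O=CC[C@@H](C)C/C=C/C(C)(C)O | intermediate
4 | (3R)-3,7-dimethyl-5-oxooct-6-enal | O=CC[C@@H](C)CC(=O)C=C(C)C | intermediate
5 | (2E)-4-chloro-3-methylbut-2-en-1-yl acetate | CC(=O)OC/C=C(\C)CCl | starting material
6 | triphenylphosphine | c1ccc(cc1)P(c1ccccc1)c1ccccc1 | starting material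
7 | [(2E)-4-(acetyloxy)-2-methylbut-2-en-1-yl]triphenylphosphonium chloride | CC(=O)OC/C=C(\C)C[P+](c1ccccc1)(c1ccccc1)c1ccccc1.[Cl-] | intermediate (not isolated)
8 | [(1E)-2-methylbuta-1,3-dien-1-yl]triphenylphosphonium chloride | C=C/C(C)=C/[P+](c1ccccc1)(c1ccccc1)c1ccccc1.[Cl-] | intermediate
9 | [(2Z,5R,6S)-5-formyl-2,6,10-trimethyl-8-oxoundeca-2,9-dien-1-yl]triphenylphosphonium chloride (2Z drawn; the allylic ylide equilibrates E/Z) | O=C[C@H](C/C=C(/C)C[P+](c1ccccc1)(c1ccccc1)c1ccccc1)[C@@H](C)CC(=O)C=C(C)C.[Cl-] | intermediate (not isolated)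
10 | α-turmerone, (6S)-2-methyl-6-[(1R)-4-methylcyclohexa-2,4-dien-1-yl]hept-2-en-4-one | CC1=CC[C@@H](C=C1)[C@@H](C)CC(=O)C=C(C)C | intermediate (not isolated)
11 | (6S)-2-methyl-6-[(1R,4R,6S)-1-methyl-7-oxabicyclo[4.1.0]hept-2-en-4-yl]hept-2-en-4-one (oxirane anti to the side chain) | C[C@]12O[C@H]1C[C@@H](C=C2)[C@@H](C)CC(=O)C=C(C)C | intermediate
12 | vanillin, 4-hydroxy-3-methoxybenzaldehyde | COc1cc(C=O)ccc1O | starting material
13 | 4-{[(1R,4S,6R)-4-hydroxy-3-methyl-6-[(2S)-6-methyl-4-oxohept-5-en-2-yl]cyclohex-2-en-1-yl]oxy}-3-methoxybenzaldehyde | COc1cc(C=O)ccc1O[C@H]1C=C(C)[C@@H](O)C[C@@H]1[C@@H](C)CC(=O)C=C(C)C | intermediate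
14 | acetylacetone, pentane-2,4-dione | CC(=O)CC(C)=O | starting material
15 | feruloylacetone, (1E,4Z)-5-hydroxy-1-(4-hydroxy-3-methoxyphenyl)hexa-1,4-dien-3-one | COc1cc(/C=C/C(=O)/C=C(O)/C)ccc1O | intermediate
16 | bisabolocurcumin ether, (1E,4Z,6E)-5-hydroxy-1-(4-hydroxy-3-methoxyphenyl)-7-(4-{[(1R,4S,6R)-4-hydroxy-3-methyl-6-[(2S)-6-methyl-4-oxohept-5-en-2-yl]cyclohex-2-en-1-yl]oxy}-3-methoxyphenyl)hepta-1,4,6-trien-3-one | COc1cc(/C=C/C(=O)/C=C(O)/C=C/c2ccc(O[C@H]3C=C(C)[C@@H](O)C[C@@H]3[C@@H](C)CC(=O)C=C(C)C)c(OC)c2)ccc1O | target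

**Step count and risks**
Total steps: 7. Longest linear sequence: 5 steps (steps 1, 2, 4, 5, 7; 1 → 3 → 4 → 11 → 13 → 16).

Step 4 is the most likely to fail. The 1,6-addition of the enamine to 8 is unprecedented and may be slow. The catalyst may be alkylated by 8, or the enamine may add to the side-chain enone. The face selectivity of the epoxidation rests on substrate bias only.
The fallback sets out from 4 and comes back at 10. Michael addition of 4 to methyl vinyl ketone under the same (R)-prolinol silyl ether catalysis gives (2R,3S)-3,7-dimethyl-5-oxo-2-(3-oxobutyl)oct-6-enal F1. Base-mediated aldol condensation (LiOH, iPrOH) closes the ring to (4R)-4-[(2S)-6-methyl-4-oxohept-5-en-2-yl]cyclohex-2-en-1-one F2. MeTi(OiPr)3 adds to the unhindered ring ketone in preference to the β,β-disubstituted side-chain enone to give (4R)-1-methyl-4-[(2S)-6-methyl-4-oxohept-5-en-2-yl]cyclohex-2-en-1-ol F3. Burgess dehydration then gives 10, which is epoxidised as in the last stage of step 4 to reach 11.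

Step 5 is the second risk. Palladium has to ionise from the face that carries the side chain. Attack at the tertiary terminus or β-hydride loss to a dienone could compete.
The fallback sets out from 10 (isolated by leaving out the peracid stage of step 4) and comes back at 13. [4+2] photooxygenation (O2, tetraphenylporphyrin, light) anti to the side chain gives the endoperoxide (6S)-2-methyl-6-[(1R,4S,7R)-5-methyl-2,3-dioxabicyclo[2.2.2]oct-5-en-7-yl]hept-2-en-4-one F4. Thiourea reduction gives the cis-diol (6S)-6-[(1R,2R,5S)-2,5-dihydroxy-4-methylcyclohex-3-en-1-yl]-2-methylhept-2-en-4-one F5. Methyl chloroformate and pyridine give the bis(methyl carbonate) F6. Pd2(dba)3/PPh3 with one equivalent of vanillin should substitute the carbonate next to the side chain, because its ionisation gives the π-allyl with the methyl-bearing terminus; double inversion gives the aryl ether carbonate F7. K2CO3 in MeOH removes the remaining carbonate to give 13.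

Step 7 is the third risk. The amine and acid of the Pabon protocol may damage the allylic ether, and the side-chain ketone may condense.
The fallback sets out from 11 and comes back at 16. Commercial curcumin and BF3·OEt2 give curcumin difluoroboron complex F8, which locks the diketone against C-allylation and acidifies the phenols. Pd-catalysed addition of F8 (3 equiv) to 11 under the conditions of step 5 gives the difluoroboron complex of the target F9. Sodium oxalate (Na2C2O4) in aqueous methanol at 65 °C removes boron to give 16.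

**Further compounds**
F1 | step 4 | (2R,3S)-3,7-dimethyl-5-oxo-2-(3-oxobutyl)oct-6-enal | O=C[C@H](CCC(C)=O)[C@@H](C)CC(=O)C=C(C)C
F2 | step 4 | (4R)-4-[(2S)-6-methyl-4-oxohept-5-en-2-yl]cyclohex-2-en-1-one | O=C1C=C[C@H](CC1)[C@@H](C)CC(=O)C=C(C)C
F3 | step 4 | (4R)-1-methyl-4-[(2S)-6-methyl-4-oxohept-5-en-2-yl]cyclohex-2-en-1-ol (C1 epimers) | CC1(O)C=C[C@H](CC1)[C@@H](C)CC(=O)C=C(C)C
F4 | step 5 | (6S)-2-methyl-6-[(1R,4S,7R)-5-methyl-2,3-dioxabicyclo[2.2.2]oct-5-en-7-yl]hept-2-en-4-one | O1[C@H]2C=C(C)[C@@H](O1)C[C@@H]2[C@@H](C)CC(=O)C=C(C)C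
F5 | step 5 | (6S)-6-[(1R,2R,5S)-2,5-dihydroxy-4-methylcyclohex-3-en-1-yl]-2-methylhept-2-en-4-one | O[C@H]1C=C(C)[C@@H](O)C[C@@H]1[C@@H](C)CC(=O)C=C(C)C
F6 | step 5 | (1R,4S,6R)-4-[(methoxycarbonyl)oxy]-3-methyl-6-[(2S)-6-methyl-4-oxohept-5-en-2-yl]cyclohex-2-en-1-yl methyl carbonate | COC(=O)O[C@H]1C=C(C)[C@@H](OC(=O)OC)C[C@@H]1[C@@H](C)CC(=O)C=C(C)C
F7 | step 5 | (1S,4R,5R)-4-(4-formyl-2-methoxyphenoxy)-2-methyl-5-[(2S)-6-methyl-4-oxohept-5-en-2-yl]cyclohex-2-en-1-yl methyl carbonate | COc1cc(C=O)ccc1O[C@H]1C=C(C)[C@@H](OC(=O)OC)C[C@@H]1[C@@H](C)CC(=O)C=C(C)C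
F8 | step 7 | curcumin difluoroboron complex | COc1cc(/C=C/C2=CC(/C=C/c3ccc(O)c(OC)c3)=[O+][B-](F)(F)O2)ccc1O
F9 | step 7 | difluoroboron complex of 16 | COc1cc(/C=C/C2=CC(/C=C/c3ccc(O[C@H]4C=C(C)[C@@H](O)C[C@@H]4[C@@H](C)CC(=O)C=C(C)C)c(OC)c3)=[O+][B-](F)(F)O2)ccc1O
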